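**Retrosynthetic overview**
1. Target 28 ⇐ hydrogenolysis of tri-O-benzyl butenolide 27; the butenolide ring (formed last) ⇐ intramolecular aldol condensation of the (benzyloxy)acetate 25 onto its aryl ketone.
2. 25 ⇐ O-acylation of α-hydroxy-β-keto ester 23 ⇐ oxidation and methanolysis of aldol adduct 21.
3. Key C–C bond (quaternary carbon to the aryl-bearing carbon): intermolecular aldol of the Seebach dioxolanone enolate from (S)-aryl-lactic acid 16 with 4-(benzyloxy)benzaldehyde 19; the temporary dioxolanone ring relays the lactate stereocentre to the quaternary centre.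
4. 16 ⇐ copper-catalysed opening of methyl (S)-glycidate 13 by the Grignard reagent of bromo-dihydrobenzofuran 12.
5. Dihydrobenzofuran ring (formed first) ⇐ 4-bromophenol by Claisen rearrangement, cross-metathesis prenylation, Shi epoxidation and 5-exo epoxide opening. Ring order: dihydrobenzofuran, dioxolanone (auxiliary), butenolide.

Assumption: the target is taken as drawn, (R) at the butenolide quaternary carbon and (S) at C-2 of the dihydrobenzofuran; 13, 19 and 24 are bought; the few percent of wrong epoxide enantiomer from step 5 is removed as a minor diastereomer by chromatography at 15.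

**Route**

Step 1
Reactants: 1 4-bromophenol; 2 allyl bromide
Product: 3 1-(allyloxy)-4-bromobenzene
Conditions: K2CO3, acetone, reflux
Reagents that add atoms: none
Why: Williamson ether synthesis, the phenoxide displacing bromide from the allylic halide by SN2.

Step 2
Reactants: 3 1-(allyloxy)-4-bromobenzene
Product: 5 2-allyl-4-bromophenol, via dienone 4 (not isolated)
Conditions: neat (or PhNEt2), 200 °C, sealed tube
Reagents that add atoms: none
Why: Aromatic Claisen rearrangement ([3,3]-sigmatropic shift, then tautomerisation) delivers the allyl group to the ortho position, the para position being blocked by bromine.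

Step 3
Reactants: 5 2-allyl-4-bromophenol
Product: 6 (2-allyl-4-bromophenoxy)(tert-butyl)dimethylsilane
Conditions: TBSCl, imidazole, DMF, rt
Reagents that add atoms: tert-butyldimethylsilyl chloride CC(C)(C)[Si](C)(C)Cl
Why: Imidazole-promoted silylation masks the phenol, which would otherwise be oxidised by the dioxirane of step 5 and open the epoxide prematurely.

Step 4
Reactants: 6 (2-allyl-4-bromophenoxy)(tert-butyl)dimethylsilane; 7 2-methylbut-2-ene
Product: 8 [4-bromo-2-(3-methylbut-2-en-1-yl)phenoxy](tert-butyl)dimethylsilane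
Conditions: second-generation Grubbs catalyst RuCl2(=CHPh)(PCy3)(H2IMes) (3 mol %), 2-methylbut-2-ene (excess)/CH2Cl2, 40 °C, sealed
Reagents that add atoms: none
Why: Olefin cross-metathesis with excess 2-methylbut-2-ene exchanges the terminal CH2 for an isopropylidene unit, giving the prenyl group with loss of propene.

Step 5
Reactants: 8 [4-bromo-2-(3-methylbut-2-en-1-yl)phenoxy](tert-butyl)dimethylsilane
Product: 9 (4-bromo-2-{[(2R)-3,3-dimethyloxiran-2-yl]methyl}phenoxy)(tert-butyl)dimethylsilane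
Conditions: D-fructose-derived Shi ketone (1,2:4,5-di-O-isopropylidene-β-D-erythro-hexo-2,3-diulo-2,6-pyranose, 30 mol %), KHSO5 (as 2KHSO5·KHSO4·K2SO4), K2CO3, Na2B4O7 buffer (pH 10.5), Bu4NHSO4, MeCN/CH2(OMe)2/H2O, 0 °C
Reagents that add atoms: potassium peroxymonosulfate [K+].[O-]S(=O)(=O)OO
Why: Shi asymmetric epoxidation, in which the chiral dioxirane attacks one face of the trisubstituted alkene through a spiro transition state and gives the (R)-epoxide (typically 90–95% ee).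

Step 6
Reactants: 9 (4-bromo-2-{[(2R)-3,3-dimethyloxiran-2-yl]methyl}phenoxy)(tert-butyl)dimethylsilane
Product: 11 2-[(2S)-5-bromo-2,3-dihydro-1-benzofuran-2-yl]propan-2-ol, via epoxy phenoxide 10 (not isolated)
Conditions: Bu4NF, THF, 0 °C → rt; H2O work-up
Reagents that add atoms: tetrabutylammonium fluoride CCCC[N+](CCCC)(CCCC)CCCC.[F-] (its cation stays only in 10)
Why: Fluoride desilylation frees the phenoxide, which opens the epoxide at the secondary carbon by 5-exo-tet SN2 with inversion, so the (R)-epoxide gives the (S)-dihydrobenzofuran.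

Step 7
Reactants: 11 2-[(2S)-5-bromo-2,3-dihydro-1-benzofuran-2-yl]propan-2-ol
Product: 12 (2S)-2-[2-(benzyloxy)propan-2-yl]-5-bromo-2,3-dihydro-1-benzofuran
Conditions: NaH, BnBr, Bu4NI (cat.), THF/DMF, 0 °C → 50 °C
Reagents that add atoms: benzyl bromide BrCc1ccccc1
Why: Williamson benzylation of the tertiary alkoxide protects the hydroxyl that would compete in the acylation of step 14, as an ether that the final hydrogenolysis removes.

Step 8
Reactants: 12 (2S)-2-[2-(benzyloxy)propan-2-yl]-5-bromo-2,3-dihydro-1-benzofuran; 13 methyl (2S)-oxirane-2-carboxylate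
Product: 15 methyl (2S)-3-{(2S)-2-[2-(benzyloxy)propan-2-yl]-2,3-dihydro-1-benzofuran-5-yl}-2-hydroxypropanoate, via aryl Grignard 14 (not isolated)
Conditions: Mg, THF, 45 °C; then CuI (10 mol %), 13, THF, −40 → −20 °C; cold 1 M HCl work-up
Reagents that add atoms: magnesium [Mg] (stays only in 14)
Why: Grignard formation followed by copper-catalysed SN2 opening of the epoxide at its unsubstituted carbon, which leaves the glycidate stereocentre untouched as the (S)-lactate.

Step 9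
Reactants: 15 methyl (2S)-3-{(2S)-2-[2-(benzyloxy)propan-2-yl]-2,3-dihydro-1-benzofuran-5-yl}-2-hydroxypropanoate
Product: 16 (2S)-3-{(2S)-2-[2-(benzyloxy)propan-2-yl]-2,3-dihydro-1-benzofuran-5-yl}-2-hydroxypropanoic acid
Conditions: LiOH, THF/H2O, 0 °C → rt; then 1 M HCl to pH 3
Reagents that add atoms: lithium hydroxide [Li+].[OH-]
Why: Mild ester saponification gives the free α-hydroxy acid without touching the α-stereocentre.

Step 10
Reactants: 16 (2S)-3-{(2S)-2-[2-(benzyloxy)propan-2-yl]-2,3-dihydro-1-benzofuran-5-yl}-2-hydroxypropanoic acid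
Product: 18 (2S,5S)-5-({(2S)-2-[2-(benzyloxy)propan-2-yl]-2,3-dihydro-1-benzofuran-5-yl}methyl)-2-tert-butyl-1,3-dioxolan-4-one, via bis-TMS derivative 17 (not isolated)
Conditions: TMSCl, Et3N, CH2Cl2, 0 °C → rt; then t-BuCHO, TMSOTf (5 mol %), CH2Cl2, −78 °C; pyridine quench
Reagents that add atoms: chlorotrimethylsilane C[Si](C)(C)Cl (stays only in 17); pivalaldehyde CC(C)(C)C=O
Why: Seebach acetalisation for self-regeneration of stereocentres, run under kinetic TMSOTf catalysis so that the lactate stereocentre sets the new acetal centre cis (2S).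

Step 11
Reactants: 18 (2S,5S)-5-({(2S)-2-[2-(benzyloxy)propan-2-yl]-2,3-dihydro-1-benzofuran-5-yl}methyl)-2-tert-butyl-1,3-dioxolan-4-one; 19 4-(benzyloxy)benzaldehyde
Product: 21 (2S,5R)-5-{[4-(benzyloxy)phenyl](hydroxy)methyl}-5-({(2S)-2-[2-(benzyloxy)propan-2-yl]-2,3-dihydro-1-benzofuran-5-yl}methyl)-2-tert-butyl-1,3-dioxolan-4-one (both carbinol epimers), via lithium enolate 20 (not isolated)
Conditions: LiN(iPr)2, THF, −78 °C; then 19, −78 °C; AcOH quench at −78 °C
Reagents that add atoms: lithium diisopropylamide CC(C)N([Li])C(C)C (lithium stays only in 20)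
Why: Intermolecular aldol addition of the dioxolanone enolate to the aldehyde on the face anti to the tert-butyl group forms the key C–C bond and sets the quaternary centre as (5R); the carbinol centre is uncontrolled and is erased in step 12.

Step 12
Reactants: 21 (2S,5R)-5-{[4-(benzyloxy)phenyl](hydroxy)methyl}-5-({(2S)-2-[2-(benzyloxy)propan-2-yl]-2,3-dihydro-1-benzofuran-5-yl}methyl)-2-tert-butyl-1,3-dioxolan-4-one
Product: 22 (2S,5R)-5-[4-(benzyloxy)benzoyl]-5-({(2S)-2-[2-(benzyloxy)propan-2-yl]-2,3-dihydro-1-benzofuran-5-yl}methyl)-2-tert-butyl-1,3-dioxolan-4-one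
Conditions: Dess–Martin periodinane, CH2Cl2, 0 °C → rt
Reagents that add atoms: none
Why: Dess–Martin oxidation converts both carbinol epimers into one aryl ketone under near-neutral conditions that leave the acetal and the non-enolisable quaternary centre intact.

Step 13
Reactants: 22 (2S,5R)-5-[4-(benzyloxy)benzoyl]-5-({(2S)-2-[2-(benzyloxy)propan-2-yl]-2,3-dihydro-1-benzofuran-5-yl}methyl)-2-tert-butyl-1,3-dioxolan-4-one
Product: 23 methyl (2R)-2-({(2S)-2-[2-(benzyloxy)propan-2-yl]-2,3-dihydro-1-benzofuran-5-yl}methyl)-3-[4-(benzyloxy)phenyl]-2-hydroxy-3-oxopropanoate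
Conditions: HCl (cat., 1.25 M in MeOH), MeOH, 45 °C
Reagents that add atoms: methanol CO
Why: Acid-catalysed methanolysis (transesterification with acetal cleavage) releases the methyl ester and the tertiary hydroxyl without an alkoxide, which avoids retro-Claisen cleavage of the β-keto ester.

Step 14
Reactants: 23 methyl (2R)-2-({(2S)-2-[2-(benzyloxy)propan-2-yl]-2,3-dihydro-1-benzofuran-5-yl}methyl)-3-[4-(benzyloxy)phenyl]-2-hydroxy-3-oxopropanoate; 24 (benzyloxy)acetyl chloride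
Product: 25 methyl (2R)-2-{[(benzyloxy)acetyl]oxy}-2-({(2S)-2-[2-(benzyloxy)propan-2-yl]-2,3-dihydro-1-benzofuran-5-yl}methyl)-3-[4-(benzyloxy)phenyl]-3-oxopropanoate
Conditions: pyridine, DMAP (cat.), CH2Cl2, 0 °C → rt
Reagents that add atoms: none
Why: DMAP-catalysed O-acylation of the only free hydroxyl by an unhindered acid chloride brings in the two remaining ring carbons and the enol oxygen in protected form.

Step 15
Reactants: 25 methyl (2R)-2-{[(benzyloxy)acetyl]oxy}-2-({(2S)-2-[2-(benzyloxy)propan-2-yl]-2,3-dihydro-1-benzofuran-5-yl}methyl)-3-[4-(benzyloxy)phenyl]-3-oxopropanoate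
Product: 27 methyl (2R)-4-(benzyloxy)-3-[4-(benzyloxy)phenyl]-2-({(2S)-2-[2-(benzyloxy)propan-2-yl]-2,3-dihydro-1-benzofuran-5-yl}methyl)-5-oxo-2,5-dihydrofuran-2-carboxylate, via aldol lactone 26 (not isolated)
Conditions: DBU, CF3CO2iPr, MeCN, 70 °C
Reagents that add atoms: none
Why: Intramolecular aldol condensation, the glycolate ester enolate adding to the more electrophilic aryl ketone (5-membered ring) and the aldol losing water (taken up by the trifluoroacetate) to give the aryl-conjugated butenolide; the quaternary centre is not involved.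

Step 16
Reactants: 27 methyl (2R)-4-(benzyloxy)-3-[4-(benzyloxy)phenyl]-2-({(2S)-2-[2-(benzyloxy)propan-2-yl]-2,3-dihydro-1-benzofuran-5-yl}methyl)-5-oxo-2,5-dihydrofuran-2-carboxylate
Product: 28 methyl (2R)-4-hydroxy-3-(4-hydroxyphenyl)-2-{[(2S)-2-(2-hydroxypropan-2-yl)-2,3-dihydro-1-benzofuran-5-yl]methyl}-5-oxo-2,5-dihydrofuran-2-carboxylate
Conditions: H2 (1 atm), Pd(OH)2/C, EtOAc/MeOH, rt
Reagents that add atoms: none
Why: Catalytic hydrogenolysis cleaves the aryl, enol and tertiary-alkyl benzyl ethers, while the tetrasubstituted enol double bond, the lactone and both stereocentres are inert.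

**Compound list**
1 | 4-bromophenol | Oc1ccc(Br)cc1 | starting material
2 | allyl bromide | C=CCBr | starting material
3 | 1-(allyloxy)-4-bromobenzene | C=CCOc1ccc(Br)cc1 | intermediate
4 | 6-allyl-4-bromocyclohexa-2,4-dien-1-one (formed in situ) | C=CCC1C=C(Br)C=CC1=O | intermediate
5 | 2-allyl-4-bromophenol | C=CCc1cc(Br)ccc1O | intermediate
6 | (2-allyl-4-bromophenoxy)(tert-butyl)dimethylsilane | C=CCc1cc(Br)ccc1O[Si](C)(C)C(C)(C)C | intermediate
7 | 2-methylbut-2-ene | CC=C(C)C | starting material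
8 | [4-bromo-2-(3-methylbut-2-en-1-yl)phenoxy](tert-butyl)dimethylsilane | CC(C)=CCc1cc(Br)ccc1O[Si](C)(C)C(C)(C)C | intermediate
9 | (4-bromo-2-{[(2R)-3,3-dimethyloxiran-2-yl]methyl}phenoxy)(tert-butyl)dimethylsilane | CC1(C)O[C@@H]1Cc1cc(Br)ccc1O[Si](C)(C)C(C)(C)C | intermediate
10 | tetrabutylammonium 4-bromo-2-{[(2R)-3,3-dimethyloxiran-2-yl]methyl}phenoxide (formed in situ) | CC1(C)O[C@@H]1Cc1cc(Br)ccc1[O-].CCCC[N+](CCCC)(CCCC)CCCC | intermediate
11 | 2-[(2S)-5-bromo-2,3-dihydro-1-benzofuran-2-yl]propan-2-ol | Brc1ccc2c(c1)C[C@@H](C(C)(C)O)O2 | intermediate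
12 | (2S)-2-[2-(benzyloxy)propan-2-yl]-5-bromo-2,3-dihydro-1-benzofuran | Brc1ccc2c(c1)C[C@@H](C(C)(C)OCc1ccccc1)O2 | intermediate
13 | methyl (2S)-oxirane-2-carboxylate (methyl (S)-glycidate) | COC(=O)[C@@H]1CO1 | starting material
14 | {(2S)-2-[2-(benzyloxy)propan-2-yl]-2,3-dihydro-1-benzofuran-5-yl}magnesium bromide (formed in situ) | Br[Mg]c1ccc2c(c1)C[C@@H](C(C)(C)OCc1ccccc1)O2 | intermediate
15 | methyl (2S)-3-{(2S)-2-[2-(benzyloxy)propan-2-yl]-2,3-dihydro-1-benzofuran-5-yl}-2-hydroxypropanoate | COC(=O)[C@@H](O)Cc1ccc2c(c1)C[C@@H](C(C)(C)OCc1ccccc1)O2 | intermediate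
16 | (2S)-3-{(2S)-2-[2-(benzyloxy)propan-2-yl]-2,3-dihydro-1-benzofuran-5-yl}-2-hydroxypropanoic acid | OC(=O)[C@@H](O)Cc1ccc2c(c1)C[C@@H](C(C)(C)OCc1ccccc1)O2 | intermediate
17 | trimethylsilyl (2S)-3-{(2S)-2-[2-(benzyloxy)propan-2-yl]-2,3-dihydro-1-benzofuran-5-yl}-2-(trimethylsilyloxy)propanoate (formed in situ) | C[Si](C)(C)OC(=O)[C@@H](O[Si](C)(C)C)Cc1ccc2c(c1)C[C@@H](C(C)(C)OCc1ccccc1)O2 | intermediate
18 | (2S,5S)-5-({(2S)-2-[2-(benzyloxy)propan-2-yl]-2,3-dihydro-1-benzofuran-5-yl}methyl)-2-tert-butyl-1,3-dioxolan-4-one | CC(C)(C)[C@@H]1OC(=O)[C@H](Cc2ccc3c(c2)C[C@@H](C(C)(C)OCc2ccccc2)O3)O1 | intermediate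
19 | 4-(benzyloxy)benzaldehyde | O=Cc1ccc(OCc2ccccc2)cc1 | starting material
20 | lithium enolate of 18 (formed in situ) | CC(C)(C)[C@@H]1OC(O[Li])=C(Cc2ccc3c(c2)C[C@@H](C(C)(C)OCc2ccccc2)O3)O1 | intermediate
21 | (2S,5R)-5-{[4-(benzyloxy)phenyl](hydroxy)methyl}-5-({(2S)-2-[2-(benzyloxy)propan-2-yl]-2,3-dihydro-1-benzofuran-5-yl}methyl)-2-tert-butyl-1,3-dioxolan-4-one (carbinol epimers) | CC(C)(C)[C@@H]1OC(=O)[C@@](Cc2ccc3c(c2)C[C@@H](C(C)(C)OCc2ccccc2)O3)(C(O)c2ccc(OCc3ccccc3)cc2)O1 | intermediate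
22 | (2S,5R)-5-[4-(benzyloxy)benzoyl]-5-({(2S)-2-[2-(benzyloxy)propan-2-yl]-2,3-dihydro-1-benzofuran-5-yl}methyl)-2-tert-butyl-1,3-dioxolan-4-one | CC(C)(C)[C@@H]1OC(=O)[C@@](Cc2ccc3c(c2)C[C@@H](C(C)(C)OCc2ccccc2)O3)(C(=O)c2ccc(OCc3ccccc3)cc2)O1 | intermediate
23 | methyl (2R)-2-({(2S)-2-[2-(benzyloxy)propan-2-yl]-2,3-dihydro-1-benzofuran-5-yl}methyl)-3-[4-(benzyloxy)phenyl]-2-hydroxy-3-oxopropanoate | COC(=O)[C@@](O)(Cc1ccc2c(c1)C[C@@H](C(C)(C)OCc1ccccc1)O2)C(=O)c1ccc(OCc2ccccc2)cc1 | intermediate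
24 | (benzyloxy)acetyl chloride | ClC(=O)COCc1ccccc1 | starting material
25 | methyl (2R)-2-{[(benzyloxy)acetyl]oxy}-2-({(2S)-2-[2-(benzyloxy)propan-2-yl]-2,3-dihydro-1-benzofuran-5-yl}methyl)-3-[4-(benzyloxy)phenyl]-3-oxopropanoate | COC(=O)[C@@](OC(=O)COCc1ccccc1)(Cc1ccc2c(c1)C[C@@H](C(C)(C)OCc1ccccc1)O2)C(=O)c1ccc(OCc2ccccc2)cc1 | intermediate
26 | methyl (2R)-4-(benzyloxy)-3-[4-(benzyloxy)phenyl]-2-({(2S)-2-[2-(benzyloxy)propan-2-yl]-2,3-dihydro-1-benzofuran-5-yl}methyl)-3-hydroxy-5-oxotetrahydrofuran-2-carboxylate (formed in situ, epimers at C-3 and C-4) | COC(=O)[C@]1(Cc2ccc3c(c2)C[C@@H](C(C)(C)OCc2ccccc2)O3)OC(=O)C(OCc2ccccc2)C1(O)c1ccc(OCc2ccccc2)cc1 | intermediate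
27 | methyl (2R)-4-(benzyloxy)-3-[4-(benzyloxy)phenyl]-2-({(2S)-2-[2-(benzyloxy)propan-2-yl]-2,3-dihydro-1-benzofuran-5-yl}methyl)-5-oxo-2,5-dihydrofuran-2-carboxylate | COC(=O)[C@]1(Cc2ccc3c(c2)C[C@@H](C(C)(C)OCc2ccccc2)O3)OC(=O)C(OCc2ccccc2)=C1c1ccc(OCc2ccccc2)cc1 | intermediate
28 | methyl (2R)-4-hydroxy-3-(4-hydroxyphenyl)-2-{[(2S)-2-(2-hydroxypropan-2-yl)-2,3-dihydro-1-benzofuran-5-yl]methyl}-5-oxo-2,5-dihydrofuran-2-carboxylate | COC(=O)[C@]1(Cc2ccc3c(c2)C[C@@H](C(C)(C)O)O3)OC(=O)C(O)=C1c1ccc(O)cc1 | target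

**Summary**
Total steps: 16. Longest linear sequence: 16 steps, from 4-bromophenol (1) to 28; compounds 13, 19 and 24 are bought.

Steps most likely to fail:

Step 8 (copper-catalysed glycidate opening; the Grignard reagent may attack the ester or homocouple). The fallback sets out from 12 and comes back at 16. Bromine–lithium exchange with n-butyllithium (THF, −78 °C) gives the aryllithium F1, and a DMF quench gives the aldehyde F2. Horner–Wadsworth–Emmons olefination with methyl 2-acetoxy-2-(dimethoxyphosphoryl)acetate (LiCl, DBU, MeCN) gives the (Z)-enol acetate F3. Asymmetric hydrogenation with [Rh(cod)((S,S)-Et-DuPhos)]OTf under H2 in MeOH should give the (S)-acetoxy ester F4; the ligand enantiomer is chosen by analogy with dehydroamino esters and should be confirmed. LiOH hydrolysis of both ester groups then rejoins the route at 16.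

Step 14 (acylation of a hindered tertiary hydroxyl flanked by an ester and a ketone). The fallback sets out from 22 and comes back at 26, reversing the order of bond formation. Methyl (benzyloxy)acetate and LiN(iPr)2 (THF, −78 °C) give the glycolate lithium enolate F5, which adds to the aryl ketone of 22 in an intermolecular aldol to give the tertiary carbinol F6. HCl/MeOH then opens the dioxolanone to the hydroxy diester F7, whose freed tertiary hydroxyl lactonises onto the glycolate ester to give 26. Dehydration to 27 follows as in step 15.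

Step 15 (the weakly acidic glycolate must enolise and close onto a deactivated aryl ketone; Dieckmann closure onto the methyl ester competes). The fallback sets out from 23 and comes back at 27. DCC/DMAP esterification with 2-(benzyloxy)-2-(diethoxyphosphoryl)acetic acid gives the phosphonoacetate F8. LiCl/DBU in MeCN then brings about an intramolecular Horner–Wadsworth–Emmons olefination of the aryl ketone, which closes the butenolide directly to 27.

**Further compounds**
F1 | step 8 | {(2S)-2-[2-(benzyloxy)propan-2-yl]-2,3-dihydro-1-benzofuran-5-yl}lithium | [Li]c1ccc2c(c1)C[C@@H](C(C)(C)OCc1ccccc1)O2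
F2 | step 8 | (2S)-2-[2-(benzyloxy)propan-2-yl]-2,3-dihydro-1-benzofuran-5-carbaldehyde | O=Cc1ccc2c(c1)C[C@@H](C(C)(C)OCc1ccccc1)O2
F3 | step 8 | methyl (2Z)-2-acetoxy-3-{(2S)-2-[2-(benzyloxy)propan-2-yl]-2,3-dihydro-1-benzofuran-5-yl}prop-2-enoate | COC(=O)/C(OC(C)=O)=C/c1ccc2c(c1)C[C@@H](C(C)(C)OCc1ccccc1)O2
F4 | step 8 | methyl (2S)-2-acetoxy-3-{(2S)-2-[2-(benzyloxy)propan-2-yl]-2,3-dihydro-1-benzofuran-5-yl}propanoate | COC(=O)[C@@H](OC(C)=O)Cc1ccc2c(c1)C[C@@H](C(C)(C)OCc1ccccc1)O2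
F5 | step 14 | lithium enolate of methyl (benzyloxy)acetate | COC(O[Li])=COCc1ccccc1
F6 | step 14 | methyl 2-(benzyloxy)-3-[4-(benzyloxy)phenyl]-3-[(2S,4R)-4-({(2S)-2-[2-(benzyloxy)propan-2-yl]-2,3-dihydro-1-benzofuran-5-yl}methyl)-2-tert-butyl-5-oxo-1,3-dioxolan-4-yl]-3-hydroxypropanoate (epimers at the two new centres) | CC(C)(C)[C@@H]1OC(=O)[C@@](Cc2ccc3c(c2)C[C@@H](C(C)(C)OCc2ccccc2)O3)(C(O)(C(OCc2ccccc2)C(=O)OC)c2ccc(OCc3ccccc3)cc2)O1
F7 | step 14 | dimethyl (2R)-4-(benzyloxy)-3-[4-(benzyloxy)phenyl]-2-({(2S)-2-[2-(benzyloxy)propan-2-yl]-2,3-dihydro-1-benzofuran-5-yl}methyl)-2,3-dihydroxypentanedioate (epimers at C-3 and C-4) | COC(=O)[C@@](O)(Cc1ccc2c(c1)C[C@@H](C(C)(C)OCc1ccccc1)O2)C(O)(C(OCc1ccccc1)C(=O)OC)c1ccc(OCc2ccccc2)cc1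
F8 | step 15 | methyl (2R)-2-{[(benzyloxy)(diethoxyphosphoryl)acetyl]oxy}-2-({(2S)-2-[2-(benzyloxy)propan-2-yl]-2,3-dihydro-1-benzofuran-5-yl}methyl)-3-[4-(benzyloxy)phenyl]-3-oxopropanoate | COC(=O)[C@@](OC(=O)C(OCc1ccccc1)P(=O)(OCC)OCC)(Cc1ccc2c(c1)C[C@@H](C(C)(C)OCc1ccccc1)O2)C(=O)c1ccc(OCc2ccccc2)cc1
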